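**Plan**
Numbering: ten-membered ring C6–C5=C4(C15H3)–C3–C2–C1=C10(C14)–C9–C8–C7; lactone ring O–C6–C7–C11(=C13H2)–C12(=O). The enabling feature is that C3 is a bare ring CH2 bonded to C4, the methyl-bearing sp2 carbon of the cis C4=C5 alkene. The carbocycle can therefore be opened at C3–C4 without touching a stereocentre.
Cuts: C3–C4 (ten-membered ring), then C6–C7 and O–C12 (lactone ring), C11–C13, C7=C11, C2–C3 and C10–C14. Finally C2 is rejoined to C7 as the unhalogenated alkene of a bromobenzene-derived cis-dihydrodiol.
Forward: the diol ring supplies C7–C8–C9–C10=C1–C2. C14 is coupled on, the ring is cleaved, C3 plus a sacrificial carboxyl carbon is added at C2, and C11/C12 and C13 are added at C7. Allylboration of (Z)-3-iodobut-2-enal brings in C4–C6/C15 and closes the lactone ring first; the ten-membered ring closes afterwards.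
Stereochemistry: C8, C9 and the cis C1=C10 geometry are carried over from the diol ring, and the acyl centre comes from (2R)-2-methylbutanoic acid. C6 and C7 arise together in a chair allylboration (anti adduct = trans-lactone, face set by C8). The Z C4=C5 geometry comes from trans-hydroalumination/iodination of but-2-yn-1-ol and is retained at nickel.

Key step: step 19

Remark: the two carbinol centres made in step 3 are erased in step 6, and 20 is racemic at a carbon that becomes sp2 in step 12, so neither affects the stereochemical outcome.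

Step 1
Reactants: 1 (1S,2S)-3-bromocyclohexa-3,5-diene-1,2-diol
Product: 2 (1S,6S)-2-bromo-6-[(tert-butyldimethylsilyl)oxy]cyclohexa-2,4-dien-1-ol (future C8 oxygen silylated; future C9 hydroxyl free)
Conditions: TBSCl (1.05 equiv), imidazole, DMF, −10 °C
Reagents that add atoms: tert-butyldimethylsilyl chloride, CC(C)(C)[Si](C)(C)Cl
Why: Selective silyl ether formation, because the hydroxyl remote from the bromine-bearing carbon is the less hindered one and is the one known to silylate first in this diol; no stereocentre is touched.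

Step 2
Reactants: 2 mono-TBS bromodienol; 3 (2R)-2-methylbutanoic acid
Product: 4 (1S,6S)-2-bromo-6-[(tert-butyldimethylsilyl)oxy]cyclohexa-2,4-dien-1-yl (2R)-2-methylbutanoate
Conditions: DCC, DMAP (10 mol %), CH2Cl2, 0 °C
Reagents that add atoms: none
Why: Steglich esterification acylates the remaining hydroxyl (C9) with retention at the carbinol and acyl centres, and the low temperature and small DMAP charge guard against racemisation of 3 and aromatisation of the diene.

Step 3
Reactants: 4 bromodienyl ester
Product: 5 2-bromo-4,5-dihydroxy-6-[(tert-butyldimethylsilyl)oxy]cyclohex-2-en-1-yl (2R)-2-methylbutanoate (new hydroxyls cis to each other and trans to the OTBS and acyloxy groups)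
Conditions: OsO4 (2 mol %), NMO, acetone/H2O, 0 °C
Reagents that add atoms: N-methylmorpholine N-oxide, C[N+]1([O-])CCOCC1; water, O
Why: Upjohn dihydroxylation attacks only the electron-richer unhalogenated alkene (future C2 and C7) of such halodienes, from the face opposite the two oxygen substituents, and the new centres are only handles for cleavage.

Step 4
Reactants: 5 bromocyclohexenediol; 6 (tributylstannyl)methanol
Product: 7 triol: 5 in which Br is replaced by CH2OH (C14)
Conditions: Pd(PPh3)4 (5 mol %), toluene, 90 °C
Reagents that add atoms: none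
Why: Stille hydroxymethylation of an alkenyl bromide forms C10–C14 with retention of the ring alkene, since insertion of zerovalent palladium into C–Br is faster than ionisation of the hindered allylic ester.

Step 5
Reactants: 7 triol
Product: 8 C14 TBS ether of 7 (ring 1,2-diol free)
Conditions: TBSCl (1.05 equiv), imidazole, CH2Cl2, 0 °C
Reagents that add atoms: tert-butyldimethylsilyl chloride, CC(C)(C)[Si](C)(C)Cl
Why: Selective silylation of the only primary hydroxyl in the presence of two flanked secondary ones is a routine steric differentiation.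

Step 6
Reactants: 8 ring diol
Product: 10 acyclic diol HOC7H2–C8H(OTBS)–C9H(O-acyl)–C10(C14H2OTBS)=C1H–C2H2OH; C9 and C2 cis on the alkene, via dialdehyde 9 (not isolated)
Conditions: NaIO4 on SiO2, CH2Cl2, rt; filter; NaBH4, EtOH, −20 °C
Reagents that add atoms: none
Why: Malaprade glycol cleavage opens the ring between C2 and C7 so that the ring-enforced cis C1=C10 geometry is kept, and immediate borohydride 1,2-reduction removes the elimination-prone C7 aldehyde before it can epimerise at C8.

Step 7
Reactants: 10 acyclic diol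
Product: 11 C2 allylic bromide with the C7 primary alcohol free
Conditions: NBS, Me2S, CH2Cl2, −30 → 0 °C
Reagents that add atoms: N-bromosuccinimide, O=C1CCC(=O)N1Br
Why: Corey–Kim halogenation converts only the allylic alkoxysulfonium salt into the bromide by SN2 attack at C2 under neutral conditions, while the saturated C7 alcohol is returned on work-up.

Step 8
Reactants: 11 bromo alcohol
Product: 12 C7 triethylsilyl ether of 11
Conditions: TESOTf, 2,6-lutidine, CH2Cl2, −78 °C
Reagents that add atoms: triethylsilyl triflate, CC[Si](CC)(CC)OS(=O)(=O)C(F)(F)F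
Why: Silylation with a non-nucleophilic base spares the allylic bromide and removes the free alkoxide that would otherwise invite TBS or acyl migration in the next step.

Step 9
Reactants: 12 TES bromide; 13 tert-butyl acetate
Product: 15 tert-butyl ester with the chain C1H=…–C2H2–C3H2–CO2tBu, via lithium enolate 14 (not isolated)
Conditions: LiN(iPr)2, THF, −78 °C; then 12, DMPU, −78 → −40 °C
Reagents that add atoms: lithium diisopropylamide, [Li+].CC(C)[N-]C(C)C (lithium of 14 only)
Why: SN2 alkylation of an acetate ester enolate at the primary allylic carbon forms C2–C3 (SN2' attack at fully substituted C10 is blocked), and at this temperature the hindered C9 ester is neither attacked nor enolised.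

Step 10
Reactants: 15 TES ether tert-butyl ester
Product: 17 C7 aldehyde OHC–C8H(OTBS)–C9H(O-acyl)–C10(CH2OTBS)=C1H–C2H2–C3H2–CO2tBu, via alkoxysulfonium chloride 16 (not isolated)
Conditions: (COCl)2, DMSO, CH2Cl2, −78 → −40 °C; Et3N, −78 → −20 °C; cold pH 7 quench
Reagents that add atoms: dimethyl sulfoxide, CS(C)=O; oxalyl chloride, O=C(Cl)C(=O)Cl (Me2S unit and chloride of 16 only)
Why: Swern oxidation applied directly to a primary triethylsilyl ether exchanges only this labile silyl group for the sulfonium unit and leaves both TBS ethers, and the cold quench limits epimerisation at C8 and loss of the C9 acyloxy group.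

Step 11
Reactants: 18 methyl 2-[bis(2,2,2-trifluoroethoxy)phosphoryl]acetate
Product: 20 methyl 2-[bis(2,2,2-trifluoroethoxy)phosphoryl]-2-bromoacetate (racemic), via sodium phosphonate carbanion 19 (not isolated)
Conditions: NaH, THF, 0 °C; Br2 (1.0 equiv), −78 °C
Reagents that add atoms: bromine, BrBr; sodium hydride, [Na+].[H-] (sodium of 19 only)
Why: Electrophilic alpha-bromination of a stabilised phosphonate carbanion is the standard access to bromophosphonoacetates.

Step 12
Reactants: 17 C7 aldehyde; 20 bromophosphonate
Product: 22 methyl (E)-2-bromo-2-enoate C8–C7H=C11(Br)–C12O2Me; C8 cis to the ester, via potassium bromophosphonate carbanion 21 (not isolated)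
Conditions: KOtBu, 18-crown-6, THF, −78 °C; then 17
Reagents that add atoms: potassium tert-butoxide, CC(C)(C)[O-].[K+] (potassium of 21 only)
Why: Horner–Wadsworth–Emmons olefination in its Still–Gennari (trifluoroethyl phosphonate) form eliminates kinetically and places the aldehyde residue cis to the ester, and the weakly basic anion at −78 °C leaves C8 and the C9 ester alone.

Step 13
Reactants: 22 (E)-bromoenoate; 23 2-(iodomethyl)-4,4,5,5-tetramethyl-1,3,2-dioxaborolane
Product: 25 allylboronate C8–C7H=C11(C13H2Bpin)–C12O2Me; C8 cis to the ester and trans to CH2B, via borylmethylzinc iodide 24 (not isolated)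
Conditions: Zn dust, THF, rt; then 22, Pd(PPh3)4 (5 mol %), THF, rt
Reagents that add atoms: zinc, [Zn] (in 24 only)
Why: Negishi coupling of a (borylmethyl)zinc halide with an alkenyl bromide forms C11–C13 with retention of geometry, the activated alpha-bromoenoate being the only site that reacts with zerovalent palladium at room temperature.

Step 14
Reactants: 26 but-2-yn-1-ol
Product: 28 (Z)-3-iodobut-2-en-1-ol, via cyclic alkenylalanate 27 (not isolated)
Conditions: NaAlH2(OCH2CH2OMe)2 (1.1 equiv), Et2O, 0 °C → rt; I2, THF, −78 °C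
Reagents that add atoms: iodine, II; sodium bis(2-methoxyethoxy)aluminium dihydride, [Na+].[AlH2-](OCCOC)OCCOC (aluminate part of 27 only)
Why: Alkoxide-directed trans-hydroalumination of a propargylic alcohol puts hydrogen on C5 and aluminium on C4 within a five-membered ring, and iodinolysis with retention gives the iodide with I cis to the carbinol carbon.

Step 15
Reactants: 28 (Z)-3-iodobut-2-en-1-ol
Product: 29 (Z)-3-iodobut-2-enal
Conditions: MnO2, CH2Cl2, rt, dark; used at once
Reagents that add atoms: none
Why: Neutral MnO2 oxidation of an allylic alcohol gives the enal without acid or base, the agents that would isomerise the Z alkene.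

Step 16
Reactants: 25 allylboronate; 29 (Z)-3-iodobut-2-enal
Product: 31 trans-alpha-methylene-gamma-lactone (O–C6; C6 bears the Z 2-iodoprop-1-enyl group; C7 bears the C8–C3 chain ending in CO2tBu), via boryl ether 30 (not isolated)
Conditions: Sc(OTf)3 (10 mol %), toluene, 0 °C → rt, dark
Reagents that add atoms: none
Why: Lewis-acid-catalysed allylboration through a closed chair followed by lactonisation: with C8 trans to CH2B the adduct is anti, which is the trans C6/C7 lactone, and allylic 1,3-strain against the cis ester holds C8–H in the alkene plane so that 29 reaches C7 opposite the branched C9 carbon, giving the C6 and C7 configurations of the target.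

Step 17
Reactants: 31 lactone tert-butyl ester
Product: 33 seco acid (C3H2–CO2H), via trimethylsilyl ester 32 (not isolated)
Conditions: TMSOTf, 2,6-lutidine, CH2Cl2, 0 °C; aqueous work-up
Reagents that add atoms: trimethylsilyl triflate, C[Si](C)(C)OS(=O)(=O)C(F)(F)F (silyl group of 32 only)
Why: Silyl-triflate-mediated cleavage of a tert-butyl ester proceeds by loss of isobutene under buffered conditions that TBS ethers, the lactone, the C9 ester and the alkenyl iodide tolerate.

Step 18
Reactants: 33 seco acid
Product: 34 N-acyloxyphthalimide (redox-active ester) of 33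
Conditions: N-hydroxyphthalimide, DIC, DMAP (5 mol %), CH2Cl2, rt
Reagents that add atoms: N-hydroxyphthalimide, ON1C(=O)c2ccccc2C1=O
Why: Carbodiimide esterification is the standard, neutral preparation of redox-active esters and touches nothing else in 33.

Step 19
Reactants: 34 seco redox-active ester with the Z C4 alkenyl iodide
Product: 35 ten-membered carbocycle fused to the lactone (target skeleton; C8 OTBS; C14H2OTBS)
Conditions: NiCl2(dme) (30 mol %), 2,2'-bipyridine (36 mol %), Bu4NBF4 (0.1 M), DMF, Zn anode, reticulated vitreous carbon cathode, undivided cell, constant current, rt; 34 added by syringe pump to a final 2 mM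
Reagents that add atoms: none
Why: Proposed new method: cathodic reduction turns the divalent nickel–bipyridine salt into low-valent nickel, which inserts into the C4–I bond with retention, while single-electron reduction of the N-acyloxyphthalimide releases phthalimide anion, CO2 and the primary C3 radical, and capture of this radical by the C4 alkenylnickel gives a trivalent alkyl(alkenyl)nickel that forms C3–C4 by reductive elimination. The closest known reaction type is the intermolecular nickel-electrocatalytic decarboxylative alkenylation of redox-active esters with alkenyl halides, and nickel-mediated reductive closures of large rings indicate that such couplings can be run intramolecularly. The ten-membered ring closes by end-to-end C(sp3)–C(sp2) coupling at the metal, that is through an eleven-membered nickelacycle that contracts on reductive elimination, not by radical addition to an alkene. No stereocentre is created, and the only stereochemical demand, the cis C4=C5 geometry fixed in 29, is met because oxidative addition and reductive elimination at an alkenyl carbon are stereoretentive. Ring closure must beat hydrodeiodination, reduction or dimerisation of the radical, its addition to the C11=C13 acceptor and ionisation of the allylic C9 ester: slow addition into a dilute cell with a high nickel loading keeps each chain nickel-bound before its radical forms, the two cis alkenes and the trans-lactone fold C3 towards C4, attack on C13 would need a strained nine-membered transition state, and the alkenyl iodide is by far the fastest electrophile for low-valent nickel. The sacrificial zinc anode keeps the medium free of base, nucleophile and oxidant, so the methylene lactone, both esters and both silyl ethers stay spectators.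

Step 20
Reactants: 35 bis-TBS macrocycle
Product: 36 C8,C14-diol (target with CH2OH at C14)
Conditions: HF·pyridine, pyridine, THF, 0 °C → rt
Reagents that add atoms: none
Why: Buffered fluoride desilylation removes both TBS ethers under mildly acidic conditions, which suppress C9-to-C8 or C9-to-C14 acyl migration and conjugate addition to the lactone.

Step 21
Reactants: 36 diol
Product: 37 target CNP0256845.2
Conditions: MnO2, CH2Cl2, rt
Reagents that add atoms: none
Why: MnO2 oxidises only the primary allylic C14 alcohol to the enal, because the C8 hydroxyl is secondary and not allylic, and no stereocentre or alkene geometry is affected.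

**Compound list**
1 | (1S,2S)-3-bromocyclohexa-3,5-diene-1,2-diol | O[C@H]1C=CC=C(Br)[C@H]1O | starting material
2 | (1S,6S)-2-bromo-6-[(tert-butyldimethylsilyl)oxy]cyclohexa-2,4-dien-1-ol | CC(C)(C)[Si](C)(C)O[C@H]1C=CC=C(Br)[C@H]1O | intermediate
3 | (2R)-2-methylbutanoic acid | OC(=O)[C@H](C)CC | starting material
4 | (1S,6S)-2-bromo-6-[(tert-butyldimethylsilyl)oxy]cyclohexa-2,4-dien-1-yl (2R)-2-methylbutanoate | CC(C)(C)[Si](C)(C)O[C@H]1C=CC=C(Br)[C@H]1OC(=O)[C@H](C)CC | intermediate
5 | bromocyclohexenediol (new cis-diol anti to OTBS and acyloxy) | CC(C)(C)[Si](C)(C)O[C@H]1[C@H](O)[C@H](O)C=C(Br)[C@H]1OC(=O)[C@H](C)CC | intermediate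
6 | (tributylstannyl)methanol | OC[Sn](CCCC)(CCCC)CCCC | starting material
7 | hydroxymethyl triol (C14 installed) | CC(C)(C)[Si](C)(C)O[C@H]1[C@H](O)[C@H](O)C=C(CO)[C@H]1OC(=O)[C@H](C)CC | intermediate
8 | C14 TBS ether, ring diol | CC(C)(C)[Si](C)(C)O[C@H]1[C@H](O)[C@H](O)C=C(CO[Si](C)(C)C(C)(C)C)[C@H]1OC(=O)[C@H](C)CC | intermediate
9 | C2,C7-dialdehyde | O=C[C@H](O[Si](C)(C)C(C)(C)C)[C@H](OC(=O)[C@H](C)CC)/C(CO[Si](C)(C)C(C)(C)C)=C\C=O | intermediate
10 | C2,C7-diol | OC[C@H](O[Si](C)(C)C(C)(C)C)[C@H](OC(=O)[C@H](C)CC)/C(CO[Si](C)(C)C(C)(C)C)=C\CO | intermediate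
11 | C2 allylic bromide, C7 alcohol | OC[C@H](O[Si](C)(C)C(C)(C)C)[C@H](OC(=O)[C@H](C)CC)/C(CO[Si](C)(C)C(C)(C)C)=C\CBr | intermediate
12 | C2 allylic bromide, C7 TES ether | CC[Si](CC)(CC)OC[C@H](O[Si](C)(C)C(C)(C)C)[C@H](OC(=O)[C@H](C)CC)/C(CO[Si](C)(C)C(C)(C)C)=C\CBr | intermediate
13 | tert-butyl acetate | CC(=O)OC(C)(C)C | starting material
14 | lithium enolate of tert-butyl acetate | [Li+].C=C([O-])OC(C)(C)C | intermediate
15 | chain-extended tert-butyl ester, C7 TES ether | CC[Si](CC)(CC)OC[C@H](O[Si](C)(C)C(C)(C)C)[C@H](OC(=O)[C@H](C)CC)/C(CO[Si](C)(C)C(C)(C)C)=C\CCC(=O)OC(C)(C)C | intermediate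
16 | C7 alkoxydimethylsulfonium chloride | C[S+](C)OC[C@H](O[Si](C)(C)C(C)(C)C)[C@H](OC(=O)[C@H](C)CC)/C(CO[Si](C)(C)C(C)(C)C)=C\CCC(=O)OC(C)(C)C.[Cl-] | intermediate
17 | C7 aldehyde | O=C[C@H](O[Si](C)(C)C(C)(C)C)[C@H](OC(=O)[C@H](C)CC)/C(CO[Si](C)(C)C(C)(C)C)=C\CCC(=O)OC(C)(C)C | intermediate
18 | methyl 2-[bis(2,2,2-trifluoroethoxy)phosphoryl]acetate | COC(=O)CP(=O)(OCC(F)(F)F)OCC(F)(F)F | starting material
19 | sodium carbanion of 18 | [Na+].COC(=O)[CH-]P(=O)(OCC(F)(F)F)OCC(F)(F)F | intermediate
20 | methyl 2-[bis(2,2,2-trifluoroethoxy)phosphoryl]-2-bromoacetate (racemic) | COC(=O)C(Br)P(=O)(OCC(F)(F)F)OCC(F)(F)F | intermediate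
21 | potassium carbanion of 20 | [K+].COC(=O)[C-](Br)P(=O)(OCC(F)(F)F)OCC(F)(F)F | intermediate
22 | (E)-2-bromo-2-enoate (C8 cis to CO2Me) | COC(=O)/C(Br)=C\[C@H](O[Si](C)(C)C(C)(C)C)[C@H](OC(=O)[C@H](C)CC)/C(CO[Si](C)(C)C(C)(C)C)=C\CCC(=O)OC(C)(C)C | intermediate
23 | 2-(iodomethyl)-4,4,5,5-tetramethyl-1,3,2-dioxaborolane | ICB1OC(C)(C)C(C)(C)O1 | starting material
24 | iodo[(4,4,5,5-tetramethyl-1,3,2-dioxaborolan-2-yl)methyl]zinc | I[Zn]CB1OC(C)(C)C(C)(C)O1 | intermediate
25 | 2-(methoxycarbonyl)allylboronate (C8 trans to CH2B) | COC(=O)/C(CB1OC(C)(C)C(C)(C)O1)=C\[C@H](O[Si](C)(C)C(C)(C)C)[C@H](OC(=O)[C@H](C)CC)/C(CO[Si](C)(C)C(C)(C)C)=C\CCC(=O)OC(C)(C)C | intermediate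
26 | but-2-yn-1-ol | CC#CCO | starting material
27 | sodium cyclic alkenylalanate (1,2-oxaluminole) | CC1=CCO[Al-]1(OCCOC)OCCOC.[Na+] | intermediate
28 | (Z)-3-iodobut-2-en-1-ol | OC/C=C(/C)I | intermediate
29 | (Z)-3-iodobut-2-enal | O=C/C=C(/C)I | intermediate
30 | anti homoallylic boryl ether (open hydroxy-ester form) | COC(=O)C(=C)[C@@H]([C@H](OB1OC(C)(C)C(C)(C)O1)/C=C(/C)I)[C@H](O[Si](C)(C)C(C)(C)C)[C@H](OC(=O)[C@H](C)CC)/C(CO[Si](C)(C)C(C)(C)C)=C\CCC(=O)OC(C)(C)C | intermediate
31 | trans-methylene lactone, tert-butyl ester | C=C1C(=O)O[C@H](/C=C(/C)I)[C@H]1[C@H](O[Si](C)(C)C(C)(C)C)[C@H](OC(=O)[C@H](C)CC)/C(CO[Si](C)(C)C(C)(C)C)=C\CCC(=O)OC(C)(C)C | intermediate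
32 | trimethylsilyl ester | C=C1C(=O)O[C@H](/C=C(/C)I)[C@H]1[C@H](O[Si](C)(C)C(C)(C)C)[C@H](OC(=O)[C@H](C)CC)/C(CO[Si](C)(C)C(C)(C)C)=C\CCC(=O)O[Si](C)(C)C | intermediate
33 | seco acid | C=C1C(=O)O[C@H](/C=C(/C)I)[C@H]1[C@H](O[Si](C)(C)C(C)(C)C)[C@H](OC(=O)[C@H](C)CC)/C(CO[Si](C)(C)C(C)(C)C)=C\CCC(=O)O | intermediate
34 | seco N-acyloxyphthalimide (key-step precursor) | C=C1C(=O)O[C@H](/C=C(/C)I)[C@H]1[C@H](O[Si](C)(C)C(C)(C)C)[C@H](OC(=O)[C@H](C)CC)/C(CO[Si](C)(C)C(C)(C)C)=C\CCC(=O)ON1C(=O)c2ccccc2C1=O | intermediate
35 | bis-TBS macrocycle (key-step product) | C=C1C(=O)O[C@@H]2/C=C(/C)CC/C=C(/CO[Si](C)(C)C(C)(C)C)[C@@H](OC(=O)[C@H](C)CC)[C@@H](O[Si](C)(C)C(C)(C)C)[C@@H]12 | intermediate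
36 | C8,C14-diol | C=C1C(=O)O[C@@H]2/C=C(/C)CC/C=C(/CO)[C@@H](OC(=O)[C@H](C)CC)[C@@H](O)[C@@H]12 | intermediate
37 | CNP0256845.2 | C=C1C(=O)O[C@@H]2/C=C(/C)CC/C=C(/C=O)[C@@H](OC(=O)[C@H](C)CC)[C@@H](O)[C@@H]12 | target

Total step count: 21.
Longest linear sequence: 18 steps (1–10, 12, 13, 16–21).

**Steps most likely to fail**

Step 19. The C3 radical may be reduced, abstract hydrogen, add to the C11=C13 acceptor or couple between molecules before it is captured at nickel, and the C4 iodide may be hydrodeiodinated. The fallback uses known reactions, closes the same bond without a free radical in the ring-forming event, sets out from 33 and returns at 35.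
- Acid 33 is coupled with 1-hydroxypyridine-2(1H)-thione (DCC, CH2Cl2, dark) to give the thiohydroxamate ester F1.
- Visible-light Barton decarboxylation in the presence of CHI3 gives the primary C3 iodide F2; iodine-atom transfer is fast enough to pre-empt cyclisation.
- Zinc dust with LiCl in THF inserts only into the sp3 C–I bond to give the alkylzinc iodide F3.
- Slow addition of this solution to PdCl2(dppf) in warm THF closes C3–C4 by an intramolecular Negishi coupling, with retention at C4.

Step 16. Addition of the hindered, electron-poor pinacol boronate may be slow. This would allow Z-to-E isomerisation of the iodoenal and erode the facial discrimination at C7. The fallback changes the boron reagent and separates addition from ring closure; it sets out from 25 and returns at 31.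
- KHF2 in MeOH/H2O converts 25 into the potassium trifluoroborate F4.
- With BF3·OEt2 in CH2Cl2 at −78 °C, the derived allyldifluoroborane adds to 29 through the same chair within minutes. After work-up this gives the anti hydroxy ester F5, at which stage the diastereomers can be separated.
- PPTS in toluene then lactonises it to 31.

Step 7. Discrimination between the two primary hydroxyls may be incomplete, and the allylic bromide may ionise and lose its alkene geometry while the free alcohol is present. The fallback differentiates the termini by oxidation level; it sets out from 10 and returns at 12.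
- MnO2 oxidises only the allylic C2 alcohol to the hydroxy enal F6.
- TESOTf with 2,6-lutidine gives the C7 TES ether enal F7.
- Luche reduction (CeCl3·7H2O, NaBH4, MeOH) gives the allylic alcohol F8.
- An Appel reaction (CBr4, PPh3, CH2Cl2, −20 °C) delivers 12.

**Further compounds**
F1 | step 19 | thiohydroxamate (Barton) ester of 33 | C=C1C(=O)O[C@H](/C=C(/C)I)[C@H]1[C@H](O[Si](C)(C)C(C)(C)C)[C@H](OC(=O)[C@H](C)CC)/C(CO[Si](C)(C)C(C)(C)C)=C\CCC(=O)ON1C=CC=CC1=S
F2 | step 19 | primary C3 iodide | C=C1C(=O)O[C@H](/C=C(/C)I)[C@H]1[C@H](O[Si](C)(C)C(C)(C)C)[C@H](OC(=O)[C@H](C)CC)/C(CO[Si](C)(C)C(C)(C)C)=C\CCI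
F3 | step 19 | C3 alkylzinc iodide | C=C1C(=O)O[C@H](/C=C(/C)I)[C@H]1[C@H](O[Si](C)(C)C(C)(C)C)[C@H](OC(=O)[C@H](C)CC)/C(CO[Si](C)(C)C(C)(C)C)=C\CC[Zn]I
F4 | step 16 | potassium allyltrifluoroborate from 25 | [K+].COC(=O)/C(C[B-](F)(F)F)=C\[C@H](O[Si](C)(C)C(C)(C)C)[C@H](OC(=O)[C@H](C)CC)/C(CO[Si](C)(C)C(C)(C)C)=C\CCC(=O)OC(C)(C)C
F5 | step 16 | anti hydroxy ester | COC(=O)C(=C)[C@@H]([C@H](O)/C=C(/C)I)[C@H](O[Si](C)(C)C(C)(C)C)[C@H](OC(=O)[C@H](C)CC)/C(CO[Si](C)(C)C(C)(C)C)=C\CCC(=O)OC(C)(C)C
F6 | step 7 | C7 hydroxy C2 enal | OC[C@H](O[Si](C)(C)C(C)(C)C)[C@H](OC(=O)[C@H](C)CC)/C(CO[Si](C)(C)C(C)(C)C)=C\C=O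
F7 | step 7 | C7 TES ether C2 enal | CC[Si](CC)(CC)OC[C@H](O[Si](C)(C)C(C)(C)C)[C@H](OC(=O)[C@H](C)CC)/C(CO[Si](C)(C)C(C)(C)C)=C\C=O
F8 | step 7 | C7 TES ether C2 allylic alcohol | CC[Si](CC)(CC)OC[C@H](O[Si](C)(C)C(C)(C)C)[C@H](OC(=O)[C@H](C)CC)/C(CO[Si](C)(C)C(C)(C)C)=C\CO
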